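The ten-membered carbocycle is opened at both bonds of the C3 ketone, which lies between sp2 carbon C4 of the Z-enone and C2, itself sp2 before epoxidation. A carbonylative Stille macrocyclisation inserts CO between an E-vinyl iodide (C2) and a Z-vinylstannane (C4), forming C2–C3, C3–C4 and the ring in one operation and giving tagitinin C. Both alkene geometries are fixed beforehand in the open chain. The seco precursor is a trans α-methylene-γ-lactone carrying the stannylpropenyl group at C6 and the C8 isobutyrate/C10 carbinol/iodovinyl chain at C7, assembled from a butenolide, a glycidol and a dithiane linchpin. Hydroxyl-guided epoxidation of C1=C2 finishes the synthesis.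

Key step: step 16

Remark: labels C1–C13 are the positions the atoms take in the target, which is (1R,2R,6R,7R,8R,10R); the stereochemical mapping was checked and needed no correction ((S)-butenolide 1 gives C6, (S)-2-methylglycidol 3 gives C10, CIP labels change only through priority changes); C11 of the aminomethyl intermediates 15–18 and 23–28 is assumed trans to the C7 side chain and is erased in step 15.

Step 1
Reactants: 1 (S)-5-(hydroxymethyl)furan-2(5H)-one
Product: 2 (S)-5-[(triethylsilyloxy)methyl]furan-2(5H)-one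
Conditions: TESCl, imidazole, CH2Cl2, 0 °C
Reagents that add atoms: chlorotriethylsilane, CC[Si](Cl)(CC)CC
Why: Imidazole-promoted silylation of the primary alcohol (silyl ether formation) leaves the C6 stereocentre untouched and gives the one silyl ether that step 9 can later oxidise selectively.

Step 2
Reactants: 3 (S)-2-methylglycidol
Product: 4 (R)-tert-butyldimethyl[(2-methyloxiran-2-yl)methoxy]silane
Conditions: TBSCl, imidazole, DMF, 0 °C → rt
Reagents that add atoms: tert-butyldimethylsilyl chloride, CC(C)(C)[Si](C)(C)Cl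
Why: Standard silyl ether formation at the primary hydroxyl; the quaternary centre is not involved (the R label arises only from the priority change).

Step 3
Reactants: 5 1,3-dithiane; 4 (R)-tert-butyldimethyl[(2-methyloxiran-2-yl)methoxy]silane
Product: 8 (R)-2-[3-(tert-butyldimethylsilyloxy)-2-methyl-2-(triethylsilyloxy)propyl]-1,3-dithiane, via 2-lithio-1,3-dithiane 6 (not isolated), via lithium alkoxide 7 (not isolated)
Conditions: 5, n-BuLi, THF, −30 °C; 4, −30 °C → rt; TESOTf, −78 → 0 °C
Reagents that add atoms: triethylsilyl trifluoromethanesulfonate, CC[Si](CC)(CC)OS(=O)(=O)C(F)(F)F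
Why: Corey–Seebach alkylation in which the dithianyl anion opens the 2,2-disubstituted epoxide by SN2 attack at its CH2 terminus (C9), so the chiral-pool C10 centre is retained, and the tertiary lithium alkoxide is silylated in the same flask.

Step 4
Reactants: 8 (R)-2-[3-(tert-butyldimethylsilyloxy)-2-methyl-2-(triethylsilyloxy)propyl]-1,3-dithiane; 2 (S)-5-[(triethylsilyloxy)methyl]furan-2(5H)-one
Product: 11 (4S,5S)-4-{2-[(R)-3-(tert-butyldimethylsilyloxy)-2-methyl-2-(triethylsilyloxy)propyl]-1,3-dithian-2-yl}-5-[(triethylsilyloxy)methyl]oxolan-2-one (trans), via lithiated dithiane 9 (not isolated), via lithium enolate 10 (not isolated)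
Conditions: 8, t-BuLi, THF/HMPA (9:1), −78 °C; then 2, −78 °C; aq NH4Cl
Reagents that add atoms: none
Why: Conjugate (1,4) addition of the HMPA-solvated 2-lithio-1,3-dithiane (acyl anion equivalent) to the butenolide occurs anti to the C6 CH2OTES group, which sets C7 trans to C6, and the enolate is protonated on quench.

Step 5
Reactants: 11 trans-lactone dithiane
Product: 12 (4S,5S)-4-[(R)-4-(tert-butyldimethylsilyloxy)-3-methyl-3-(triethylsilyloxy)butanoyl]-5-[(triethylsilyloxy)methyl]oxolan-2-one
Conditions: MeI, NaHCO3, MeCN/H2O (4:1), 40 °C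
Reagents that add atoms: water, O
Why: Alkylative dithiane hydrolysis (S-methylation, then attack of water) under bicarbonate buffer unmasks the C8 ketone without touching silyl ethers or lactone, and the enolisable C7 remains in the favoured trans arrangement.

Step 6
Reactants: 12 C8 ketone
Product: 13 (4R,5S)-4-[(1R,3R)-4-(tert-butyldimethylsilyloxy)-1-hydroxy-3-methyl-3-(triethylsilyloxy)butyl]-5-[(triethylsilyloxy)methyl]oxolan-2-one
Conditions: (S)-Me-CBS (1 equiv), BH3·SMe2, THF, −30 °C; MeOH
Reagents that add atoms: none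
Why: Corey–Bakshi–Shibata reduction in which the (S)-oxazaborolidine takes the α-branched ring carbon C7 as the large and CH2-9 as the small ketone substituent and delivers hydride to the face that gives the (8R) carbinol, so C8 is set by the catalyst because the lactone ring offers little facial bias of its own; the lactone is not reduced at −30 °C.

Step 7
Reactants: 13 C8 alcohol
Product: 16 (3R,4R,5S)-3-[(dimethylamino)methyl]-4-[(1R,3R)-4-(tert-butyldimethylsilyloxy)-1-hydroxy-3-methyl-3-(triethylsilyloxy)butyl]-5-[(triethylsilyloxy)methyl]oxolan-2-one, via dilithium alkoxide enolate 14 (not isolated), via lithium alkoxide 15 (not isolated)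
Conditions: LDA (2.3 equiv), THF, −78 °C; CH2=NMe2+ I−, −78 → 0 °C; aq NH4Cl
Reagents that add atoms: N,N-dimethylmethyleneiminium iodide (Eschenmoser's salt), C=[N+](C)C.[I-]
Why: Mannich aminomethylation of the lactone enolate (formed beside the C8 alkoxide, before any ester with α-hydrogens is present) occurs at C11 anti to the C7 side chain and installs C13 as a β-amino lactone, a masked α-methylene lactone that is inert to the ylide, palladium and chromium steps ahead.

Step 8
Reactants: 16 amino alcohol
Product: 17 C8 isobutyrate of 16 (6S,7R,8R,10R,11R)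
Conditions: (i-PrCO)2O, DMAP, Et3N, CH2Cl2, 0 °C → rt
Reagents that add atoms: isobutyric anhydride, CC(C)C(=O)OC(=O)C(C)C
Why: DMAP-catalysed acyl transfer esterifies the only free hydroxyl with retention at C8, and the trans 6,12-lactone is the thermodynamically preferred lactone, so translactonisation to O8 is not expected.

Step 9
Reactants: 17 C8 isobutyrate
Product: 18 C5 aldehyde (CHO on C6 in place of CH2OTES; 6S,7R,8R,10R,11R)
Conditions: (COCl)2, DMSO, CH2Cl2, −78 → −30 °C; Et3N, −78 → 0 °C
Reagents that add atoms: none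
Why: Swern oxidation applied directly to the primary triethylsilyl ether, which the chlorosulfonium reagent cleaves and oxidises in one operation while the primary TBS and tertiary TES ethers are inert; the aldehyde is used at once.

Step 10
Reactants: 18 C5 aldehyde; 19 ethyltriphenylphosphonium bromide
Product: 23 (Z)-vinyl iodide (C6 bears (Z)-CH=C(I)CH3 with iodine cis to C6), via ethylidenetriphenylphosphorane 20 (not isolated), via (1-iodoethyl)triphenylphosphonium iodide 21 (not isolated), via (1-iodoethylidene)triphenylphosphorane 22 (not isolated)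
Conditions: 19, n-BuLi, THF, 0 °C; I2, −78 °C; NaHMDS, −78 → −20 °C; then 18, −78 °C
Reagents that add atoms: iodine, II
Why: Stork–Zhao olefination with the α-iodo ylide gives the (Z)-2-iodoalkene under kinetic control, and at −78 °C addition to the aldehyde outruns epimerisation of the α-acyloxy centre C6.

Step 11
Reactants: 23 (Z)-vinyl iodide
Product: 24 (Z)-vinylstannane (SnBu3 in place of I at C4)
Conditions: (Bu3Sn)2, PdCl2(MeCN)2 (cat.), NMP, 25–40 °C, dark
Reagents that add atoms: hexabutylditin, CCCC[Sn](CCCC)(CCCC)[Sn](CCCC)(CCCC)CCCC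
Why: Palladium-catalysed stannylation of a vinyl iodide with a distannane (oxidative addition, Sn–Sn transmetalation, reductive elimination) proceeds with retention of alkene geometry, and the saturated amino lactone offers no alkene for a competing Heck closure.

Step 12
Reactants: 24 (Z)-vinylstannane
Product: 25 diol (C1 CH2OH and C10 OH free)
Conditions: HF·pyridine, pyridine, THF, 0 °C → rt
Reagents that add atoms: none
Why: Fluoride-mediated desilylation under pyridine buffer removes the primary TBS and the tertiary TES ether together, conditions that should spare vinylstannane, ester and lactone.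

Step 13
Reactants: 25 diol
Product: 26 α-hydroxy aldehyde (C1 CHO)
Conditions: SO3·pyridine, DMSO, i-Pr2NEt, CH2Cl2, 0 °C
Reagents that add atoms: none
Why: Parikh–Doering oxidation converts the primary alcohol to the aldehyde; the tertiary C10 hydroxyl cannot be oxidised and the quaternary α-carbon cannot epimerise.

Step 14
Reactants: 26 α-hydroxy aldehyde
Product: 27 (E)-vinyl iodide at C1=C2 (amine-masked seco compound)
Conditions: CrCl2, CHI3, THF/1,4-dioxane (1:6), 0 °C → rt, dark
Reagents that add atoms: iodoform, IC(I)I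
Why: Takai olefination through the gem-dichromium reagent gives the (E)-iodoalkene and tolerates the free tertiary hydroxyl, the amine and the vinylstannane.

Step 15
Reactants: 27 (E)-vinyl iodide
Product: 29 seco vinyl iodide–vinylstannane α-methylene lactone (6S,7R,8R,10R), via trimethylammonium iodide 28 (not isolated)
Conditions: MeI, MeCN, rt; then NaHCO3, CH2Cl2/H2O, rt
Reagents that add atoms: none
Why: Exhaustive N-methylation followed by E1cB (Hofmann-type) loss of trimethylamine from the β-ammonio lactone unveils the C11=C13 methylene without acid or strong base, which vinylstannane, vinyl iodide and ester tolerate.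

Step 16
Reactants: 29 seco vinyl iodide–vinylstannane α-methylene lactone; 30 carbon monoxide
Product: 31 tagitinin C (6R,7R,8R,10R; 1E,4Z)
Conditions: Pd2(dba)3·CHCl3 (10 mol %), AsPh3 (40 mol %), 30 (3 atm), DMF/THF (1:1), 50 °C, slow addition to 1 mM, dark
Reagents that add atoms: none
Why: Pd(0) adds oxidatively to the C2–I bond, CO inserts to give the C3 acylpalladium, the C4 (Z)-vinylstannane transmetalates intramolecularly and acyl–vinyl reductive elimination releases the cross-conjugated dienone. The closest known reaction is the carbonylative Stille coupling of vinyl iodides with vinylstannanes to divinyl ketones, including its macrocyclising variant. The ten-membered ring is closed end to end at C3–C4 by transmetalation and reductive elimination on the acylpalladium tether, C2–C3 having been formed just before by CO insertion. No stereocentre is created, and the E (C1=C2) and Z (C4=C5) geometries are carried over because every elementary step is stereoretentive at sp2 carbon. The selectivity needed is CO insertion before transmetalation and cyclisation before oligomerisation, which CO pressure, the strain of the nine-membered diene that direct coupling would give, the slow transmetalation of the α-methyl stannane, high dilution and the turn imposed by the trans-lactone and Z-alkene should secure. The E geometry keeps the C10 hydroxyl from trapping the acylpalladium as a butenolide, and the α-methylene lactone lies too far from C2 for Heck insertion.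

Step 17
Reactants: 31 tagitinin C
Product: 32 tagitinin C 1,2-epoxide (1R,2R,6R,7R,8R,10R), the target
Conditions: t-BuOOH (decane), DBU (cat.), CH2Cl2, −20 → 0 °C, dark
Reagents that add atoms: tert-butyl hydroperoxide, CC(C)(C)OO
Why: Weitz–Scheffer nucleophilic epoxidation in which tert-butylperoxide adds to C1 of the disubstituted C1=C2–C3=O enone on the exposed face flanked by the C10 hydroxyl (hydrogen-bond guidance, and less hindered than the methyl-bearing face) and the enolate closes onto oxygen to give the trans (1R,2R)-epoxide, the α-methyl enone C4=C5 and the lactone acrylate being less electrophilic towards peroxide.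

Compound list
1 | (S)-5-(hydroxymethyl)furan-2(5H)-one | OC[C@H]1OC(=O)C=C1 | starting material
2 | (S)-5-[(triethylsilyloxy)methyl]furan-2(5H)-one | CC[Si](CC)(CC)OC[C@H]1OC(=O)C=C1 | intermediate
3 | (S)-2-methylglycidol | OC[C@@]1(C)CO1 | starting material
4 | (R)-tert-butyldimethyl[(2-methyloxiran-2-yl)methoxy]silane | CC(C)(C)[Si](C)(C)OC[C@@]1(C)CO1 | intermediate
5 | 1,3-dithiane | C1CSCSC1 | starting material
6 | 2-lithio-1,3-dithiane | [Li]C1SCCCS1 | intermediate
7 | lithium (R)-1-(tert-butyldimethylsilyloxy)-3-(1,3-dithian-2-yl)-2-methylpropan-2-olate | CC(C)(C)[Si](C)(C)OC[C@](C)([O-])CC1SCCCS1.[Li+] | intermediate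
8 | (R)-2-[3-(tert-butyldimethylsilyloxy)-2-methyl-2-(triethylsilyloxy)propyl]-1,3-dithiane | CC(C)(C)[Si](C)(C)OC[C@](C)(O[Si](CC)(CC)CC)CC1SCCCS1 | intermediate
9 | 2-lithio derivative of 8 | CC(C)(C)[Si](C)(C)OC[C@](C)(O[Si](CC)(CC)CC)CC1([Li])SCCCS1 | intermediate
10 | lithium enolate of lactone 11 | CC[Si](CC)(CC)OC[C@H]1OC(O[Li])=C[C@@H]1C2(C[C@@](C)(O[Si](CC)(CC)CC)CO[Si](C)(C)C(C)(C)C)SCCCS2 | intermediate
11 | (4S,5S)-4-{2-[(R)-3-(tert-butyldimethylsilyloxy)-2-methyl-2-(triethylsilyloxy)propyl]-1,3-dithian-2-yl}-5-[(triethylsilyloxy)methyl]oxolan-2-one (4,5-trans) | CC[Si](CC)(CC)OC[C@H]1OC(=O)C[C@@H]1C2(C[C@@](C)(O[Si](CC)(CC)CC)CO[Si](C)(C)C(C)(C)C)SCCCS2 | intermediate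
12 | (4S,5S)-4-[(R)-4-(tert-butyldimethylsilyloxy)-3-methyl-3-(triethylsilyloxy)butanoyl]-5-[(triethylsilyloxy)methyl]oxolan-2-one | CC[Si](CC)(CC)OC[C@H]1OC(=O)C[C@@H]1C(=O)C[C@@](C)(O[Si](CC)(CC)CC)CO[Si](C)(C)C(C)(C)C | intermediate
13 | (4R,5S)-4-[(1R,3R)-4-(tert-butyldimethylsilyloxy)-1-hydroxy-3-methyl-3-(triethylsilyloxy)butyl]-5-[(triethylsilyloxy)methyl]oxolan-2-one | CC[Si](CC)(CC)OC[C@H]1OC(=O)C[C@@H]1[C@H](O)C[C@@](C)(O[Si](CC)(CC)CC)CO[Si](C)(C)C(C)(C)C | intermediate
14 | dilithium alkoxide enolate of 13 | CC[Si](CC)(CC)OC[C@H]1OC(O[Li])=C[C@@H]1[C@H](O[Li])C[C@@](C)(O[Si](CC)(CC)CC)CO[Si](C)(C)C(C)(C)C | intermediate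
15 | lithium C8 alkoxide of 16 | CC[Si](CC)(CC)OC[C@H]1OC(=O)[C@@H](CN(C)C)[C@@H]1[C@H](O[Li])C[C@@](C)(O[Si](CC)(CC)CC)CO[Si](C)(C)C(C)(C)C | intermediate
16 | (3R,4R,5S)-3-[(dimethylamino)methyl]-4-[(1R,3R)-4-(tert-butyldimethylsilyloxy)-1-hydroxy-3-methyl-3-(triethylsilyloxy)butyl]-5-[(triethylsilyloxy)methyl]oxolan-2-one | CC[Si](CC)(CC)OC[C@H]1OC(=O)[C@@H](CN(C)C)[C@@H]1[C@H](O)C[C@@](C)(O[Si](CC)(CC)CC)CO[Si](C)(C)C(C)(C)C | intermediate
17 | C8 isobutyrate of 16 (6S,7R,8R,10R,11R) | CC[Si](CC)(CC)OC[C@H]1OC(=O)[C@@H](CN(C)C)[C@@H]1[C@H](OC(=O)C(C)C)C[C@@](C)(O[Si](CC)(CC)CC)CO[Si](C)(C)C(C)(C)C | intermediate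
18 | C5 aldehyde: 17 with CHO on C6 in place of CH2OTES (6S,7R,8R,10R,11R) | O=C[C@H]1OC(=O)[C@@H](CN(C)C)[C@@H]1[C@H](OC(=O)C(C)C)C[C@@](C)(O[Si](CC)(CC)CC)CO[Si](C)(C)C(C)(C)C | intermediate
19 | ethyltriphenylphosphonium bromide | CC[P+](c1ccccc1)(c1ccccc1)c1ccccc1.[Br-] | starting material
20 | ethylidenetriphenylphosphorane | CC=P(c1ccccc1)(c1ccccc1)c1ccccc1 | intermediate
21 | (1-iodoethyl)triphenylphosphonium iodide | CC(I)[P+](c1ccccc1)(c1ccccc1)c1ccccc1.[I-] | intermediate
22 | (1-iodoethylidene)triphenylphosphorane | CC(I)=P(c1ccccc1)(c1ccccc1)c1ccccc1 | intermediate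
23 | (Z)-vinyl iodide: C6 bears (Z)-CH=C(I)CH3, iodine cis to C6 (6S,7R,8R,10R,11R) | C/C(I)=C/[C@H]1OC(=O)[C@@H](CN(C)C)[C@@H]1[C@H](OC(=O)C(C)C)C[C@@](C)(O[Si](CC)(CC)CC)CO[Si](C)(C)C(C)(C)C | intermediate
24 | (Z)-vinylstannane: 23 with SnBu3 in place of iodine | C/C([Sn](CCCC)(CCCC)CCCC)=C/[C@H]1OC(=O)[C@@H](CN(C)C)[C@@H]1[C@H](OC(=O)C(C)C)C[C@@](C)(O[Si](CC)(CC)CC)CO[Si](C)(C)C(C)(C)C | intermediate
25 | diol: 24 with free C1 CH2OH and C10 OH | C/C([Sn](CCCC)(CCCC)CCCC)=C/[C@H]1OC(=O)[C@@H](CN(C)C)[C@@H]1[C@H](OC(=O)C(C)C)C[C@@](C)(O)CO | intermediate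
26 | α-hydroxy aldehyde: 25 with CHO at C1 | C/C([Sn](CCCC)(CCCC)CCCC)=C/[C@H]1OC(=O)[C@@H](CN(C)C)[C@@H]1[C@H](OC(=O)C(C)C)C[C@@](C)(O)C=O | intermediate
27 | (E)-vinyl iodide at C1=C2, amine-masked seco compound | C/C([Sn](CCCC)(CCCC)CCCC)=C/[C@H]1OC(=O)[C@@H](CN(C)C)[C@@H]1[C@H](OC(=O)C(C)C)C[C@@](C)(O)/C=C/I | intermediate
28 | trimethylammonium iodide of 27 | C/C([Sn](CCCC)(CCCC)CCCC)=C/[C@H]1OC(=O)[C@@H](C[N+](C)(C)C)[C@@H]1[C@H](OC(=O)C(C)C)C[C@@](C)(O)/C=C/I.[I-] | intermediate
29 | seco vinyl iodide–vinylstannane α-methylene lactone (6S,7R,8R,10R; C4 Z-stannane, C2 E-iodide) | C=C1C(=O)O[C@H](/C=C(/C)[Sn](CCCC)(CCCC)CCCC)[C@H]1[C@H](OC(=O)C(C)C)C[C@@](C)(O)/C=C/I | intermediate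
30 | carbon monoxide | [C-]#[O+] | starting material
31 | tagitinin C (6R,7R,8R,10R; 1E,4Z) | C=C1C(=O)O[C@@H]2/C=C(/C)C(=O)/C=C/[C@](C)(O)C[C@@H](OC(=O)C(C)C)[C@@H]12 | intermediate
32 | tagitinin C 1,2-epoxide (1R,2R,6R,7R,8R,10R) | C=C1C(=O)O[C@@H]2/C=C(/C)C(=O)[C@@H]3O[C@H]3[C@](C)(O)C[C@@H](OC(=O)C(C)C)[C@@H]12 | target

Total step count: 17. Longest linear sequence: 16 steps (from 3 through steps 2–17).

Steps most likely to fail

Step 16. Ring closure may lose to intermolecular coupling, transmetalation may precede CO insertion, or the stannane may be lost by protodestannylation. The fallback forms C2–C3 before cyclisation and closes only C3–C4 without CO. It sets out from aldehyde 26: Wittig olefination with S-ethyl 2-(triphenylphosphoranylidene)ethanethioate (CH2Cl2, rt) should give the (E)-enethioate seco stannane F1. MeI then NaHCO3, as in step 15, should give the α-methylene thioester F2. Intramolecular Liebeskind–Srogl thioester–stannane coupling (Pd2(dba)3, tri(2-furyl)phosphine, copper(I) diphenylphosphinate, THF, high dilution) then closes the ring and comes back to the route at 31.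

Step 17. Peroxide addition to the exocyclic methylene lactone or to the C4=C5 enone may compete with attack at C1, or the oxygen may be delivered to the wrong face. The fallback masks the most reactive acceptor before oxidation. It sets out from 31: dimethylamine (THF, 0 °C) should add to C13 to give the amino lactone 13-(dimethylamino)-11,13-dihydrotagitinin C F3. The same t-BuOOH/DBU epoxidation then has only the two enones to choose from and should give the amino epoxide F4. MeI followed by NaHCO3 regenerates the methylene lactone and comes back to the route at 32.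

Step 6. Hydride delivery may discriminate poorly between the two ketone faces, because C7 and the neopentyl-like CH2-9 are of similar size. The fallback replaces catalyst control by hydroxyl-directed reduction. It sets out from ketone 12: MeNH(OMe)·HCl/Me3Al (CH2Cl2, 0 °C) opens the lactone to the C6-hydroxy Weinreb amide F5. Evans–Saksena reduction (Me4NBH(OAc)3, MeCN/AcOH, −30 °C) delivers hydride from the C6-bound borate and should give the 6,8-anti diol F6. PPTS (CH2Cl2) relactonises through the C6 hydroxyl, the trans 6,12-lactone being favoured over the cis 8,12-isomer, and comes back to the route at 13.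

Further compounds
F1 | step 16 | (E)-enethioate seco stannane: 27 with CH=CH–C(=O)SEt in place of CH=CHI | C/C([Sn](CCCC)(CCCC)CCCC)=C/[C@H]1OC(=O)[C@@H](CN(C)C)[C@@H]1[C@H](OC(=O)C(C)C)C[C@@](C)(O)/C=C/C(=O)SCC
F2 | step 16 | α-methylene thioester: 29 with C(=O)SEt in place of iodine on C2 | C=C1C(=O)O[C@H](/C=C(/C)[Sn](CCCC)(CCCC)CCCC)[C@H]1[C@H](OC(=O)C(C)C)C[C@@](C)(O)/C=C/C(=O)SCC
F3 | step 17 | (11R)-13-(dimethylamino)-11,13-dihydrotagitinin C | CN(C)C[C@@H]1C(=O)O[C@@H]2/C=C(/C)C(=O)/C=C/[C@](C)(O)C[C@@H](OC(=O)C(C)C)[C@@H]12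
F4 | step 17 | (11R)-13-(dimethylamino)-11,13-dihydrotagitinin C (1R,2R)-epoxide | CN(C)C[C@@H]1C(=O)O[C@@H]2/C=C(/C)C(=O)[C@@H]3O[C@H]3[C@](C)(O)C[C@@H](OC(=O)C(C)C)[C@@H]12
F5 | step 6 | C6-hydroxy C8-keto Weinreb amide from opening of lactone 12 | CC[Si](CC)(CC)OC[C@@H](O)[C@H](CC(=O)N(C)OC)C(=O)C[C@@](C)(O[Si](CC)(CC)CC)CO[Si](C)(C)C(C)(C)C
F6 | step 6 | 6,8-anti diol Weinreb amide (8R) | CC[Si](CC)(CC)OC[C@@H](O)[C@H](CC(=O)N(C)OC)[C@H](O)C[C@@](C)(O[Si](CC)(CC)CC)CO[Si](C)(C)C(C)(C)C
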